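**Plan**

- Retrosynthesis: the C15 acetate, the C14–C15 bond and the C13 methyl are cut first (carboalumination of a terminal alkyne). The C9–C11 bond is cut next (Grignard addition to a C9 ketone, then allylic hydrogenolysis), then the two C–O bonds (dihydroxylation of a ring A C2=C3 alkene). Ring A is cut last, at C1–C10 and C3–C4, which leaves 6-methylcarvone and a three-carbon Z-iodoallyl linchpin.
- Forward: ring B is bought as (S)-carvone and C-methylated. Ring A is then annulated in one flask, without work-up between the stages: enolate alkylation at C10, then reductive Heck closure at C4. The side chain is attached at C9 and completed last.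
- Enabling feature: C10 is the alpha carbon of the ring B ketone (C9) and C4 is the internal carbon of the isopropenyl group on C5, so an enolate carbon and a palladium-accepting carbon sit 1,3 across C5. Because C4 ends up quaternary, the alkylpalladium cannot eliminate and is reduced to the second C4 methyl. The Z-vinyl iodide leaves the C2=C3 alkene that later becomes the diol.
- Stereochemistry: C5 comes from carvone; C10 from alkylation anti to the isopropenyl group; C2 and C3 from osmylation anti to the axial methyls on C4 and C10; C9 from palladium hydride delivery anti to a carbonate whose position is set by Grignard attack anti to CH3-10; 13E from syn-carboalumination.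

Key step: step 4

Remark on the chemistry: the SMILES describes an ent-labdane (CH3-10 and the C9 side chain on one face; H-5, H-9 and both hydroxyls on the other), so (S)-(+)-carvone is the matching enantiomer. Atom numbers in the text are labdane numbers.

**Route**

Step 1
Reactants: 1 ethyl (Z)-3-iodoprop-2-enoate
Product: 2 (Z)-3-iodoprop-2-en-1-ol
Conditions: i-Bu2AlH (2.2 equiv), CH2Cl2, −78 to 0 °C; aqueous potassium sodium tartrate work-up
Reagents that add atoms: none
Why: 1,2-Reduction of the ester by i-Bu2AlH should give the allylic alcohol and leave the vinyl iodide and its Z geometry untouched at low temperature.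

Step 2
Reactants: 2 (Z)-3-iodoprop-2-en-1-ol
Product: 3 (Z)-3-bromo-1-iodoprop-1-ene
Conditions: CBr4, PPh3, CH2Cl2, 0 °C
Reagents that add atoms: tetrabromomethane BrC(Br)(Br)Br
Why: Appel bromination converts the primary allylic alcohol into the bromide under neutral conditions that should not isomerise the Z-vinyl iodide.

Step 3
Reactants: 4 (S)-(+)-carvone
Product: 6 (5S)-2,6-dimethyl-5-(prop-1-en-2-yl)cyclohex-2-en-1-one (6-methylcarvone), via lithium dienolate 5 (not isolated)
Conditions: LiN(i-Pr)2, THF, −78 °C; MeI, −78 to 0 °C
Reagents that add atoms: iodomethane CI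
Why: Kinetic deprotonation at the alpha-prime carbon (the future C10) and C-methylation of the cross-conjugated dienolate (enolate alkylation) should give 6 as a mixture of epimers at that carbon, which is of no consequence because the centre is enolised again in step 4.

Step 4
Reactants: 6 6-methylcarvone; 3 (Z)-3-bromo-1-iodoprop-1-ene
Product: 9 (4aR,8aR)-2,5,5,8a-tetramethyl-4a,5,8,8a-tetrahydronaphthalen-1(4H)-one, via lithium enolate 7 (not isolated), via vinyl iodide 8 (not isolated)
Conditions: LiN(i-Pr)2, THF, −78 °C; 3, −78 to 0 °C; then DMF, Pd(OAc)2 (10 mol %), PPh3 (25 mol %), HCO2Na, 70 °C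
Reagents that add atoms: none
Why: Enolate 7 is C-alkylated at C10 by the allylic bromide end of 3 on the face opposite the isopropenyl group (enolate alkylation, axial attack anti to the C5 substituent), then zerovalent palladium inserts into the Z-vinyl iodide of 8, the vinylpalladium adds C3 to C4 of the isopropenyl group, and the resulting neopentyl alkylpalladium, which has no beta-hydrogen because C4 is now quaternary, is cleaved by formate-derived hydride to the second C4 methyl (intramolecular reductive Heck reaction). The closest known reaction types are the anti-selective second alkylation of 6-alkylcarvone enolates and reductive Heck cyclisations of vinyl halides onto 1,1-disubstituted alkenes that create quaternary carbons. Ring A closes in the 6-exo-trig mode, which syn-carbopalladation favours over 7-endo, and the Z geometry of the halide both allows closure and leaves C2=C3 inside the new ring. The only new stereocentre, C10, is controlled by the carvone-derived C5 centre, which places C1 trans to C4 as the trans ring fusion requires, while C4 carries two methyl groups and is not stereogenic. The step needs C- over O-alkylation (lithium enolate and soft allylic bromide in THF), insertion into the isopropenyl group in preference to the enone alkene (the enone carbon within reach is fully substituted and accessible only from the diaxial conformer), and hydride capture faster than 3-exo closure onto the new ring alkene (excess formate).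

Step 5
Reactants: 9 bicyclic dienone
Product: 10 (4aR,8aR)-6,7-cis-dihydroxy-2,5,5,8a-tetramethyl-4a,5,6,7,8,8a-hexahydronaphthalen-1(4H)-one (labdane C2 and C3 hydroxyls, both on the H-5 face, anti to CH3-10)
Conditions: OsO4 (2 mol %), N-methylmorpholine N-oxide, acetone/H2O, 23 °C
Reagents that add atoms: osmium tetroxide O=[Os](=O)(=O)=O; N-methylmorpholine N-oxide C[N+]1([O-])CCOCC1; water O
Why: Upjohn syn-dihydroxylation should take the electron-rich ring A alkene in preference to the electron-poor enone alkene and from the face opposite the axial methyl groups on C4 and C10, which sets C2 and C3 together as the cis-diol anti to CH3-10.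

Step 6
Reactants: 10 diol
Product: 11 2,3-O-isopropylidene derivative (acetonide) of 10
Conditions: 2,2-dimethoxypropane, pyridinium p-toluenesulfonate (cat.), CH2Cl2, 23 °C
Reagents that add atoms: 2,2-dimethoxypropane COC(C)(C)OC
Why: Acid-catalysed transacetalisation of the cis-vicinal diol gives the five-membered isopropylidene acetal, which masks both hydroxyls for the organometallic steps.

Step 7
Reactants: 11 acetonide ketone; 12 (4-bromobut-1-yn-1-yl)trimethylsilane
Product: 15 methyl carbonate of the C9 tertiary allylic alcohol (4-(trimethylsilyl)but-3-ynyl chain on the H-5 face, carbonate oxygen on the CH3-10 face; 2,3-acetonide), via Grignard reagent 13 (not isolated), via magnesium alkoxide 14 (not isolated)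
Conditions: 12, Mg, THF, 23 °C; then 11, LaCl3·2LiCl (30 mol %), THF, −78 to 0 °C; then ClCO2Me, 0 to 23 °C
Reagents that add atoms: methyl chloroformate COC(=O)Cl
Why: 1,2-Addition of Grignard reagent 13 to the hindered enone carbonyl (lanthanum salt activation favours carbonyl over conjugate addition) should occur axially on the face opposite the axial C10 methyl, and O-acylation of alkoxide 14 in the same flask gives the tertiary allylic carbonate with its oxygen on the CH3-10 face.

Step 8
Reactants: 15 tertiary allylic carbonate
Product: 16 2,3-O-isopropylidene-14-(trimethylsilyl)-15,16-dinor-ent-labd-7-en-13-yne-2α,3α-diol (H-9 on the H-5 face, side chain cis to CH3-10)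
Conditions: Pd(OAc)2 (5 mol %), n-Bu3P (5 mol %), HCO2H, Et3N, THF, 23 to 50 °C
Reagents that add atoms: none
Why: Palladium-catalysed formate hydrogenolysis of an allylic carbonate: zerovalent palladium ionises the carbonate with inversion and so sits on the face opposite CH3-10, and hydride is passed from palladium to the more substituted allyl terminus C9, which should give the less substituted C7=C8 alkene and H-9 on the H-5 face with the side chain equatorial.

Step 9
Reactants: 16 silyl alkyne
Product: 17 2,3-O-isopropylidene-15,16-dinor-ent-labd-7-en-13-yne-2α,3α-diol (terminal alkyne)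
Conditions: K2CO3 (cat.), MeOH, 23 °C
Reagents that add atoms: none
Why: Base-catalysed methanolysis of the alkynyl C–Si bond (protodesilylation) frees the terminal alkyne without touching the acetonide or the ring alkene.

Step 10
Reactants: 17 terminal alkyne
Product: 20 2,3-O-isopropylidene-ent-labda-7,13E-diene-2α,3α,15-triol, via alkenylalane 18 (not isolated), via lithium alanate 19 (not isolated)
Conditions: Me3Al, Cp2ZrCl2 (20 mol %), CH2Cl2, −20 to 23 °C; volatiles removed; n-BuLi, hexane/THF, −78 °C; (CH2O)n, 23 °C; aqueous potassium sodium tartrate work-up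
Reagents that add atoms: trimethylaluminium C[Al](C)C; paraformaldehyde (as formaldehyde) C=O
Why: Zirconium-catalysed methylalumination (Negishi carboalumination) adds CH3 and aluminium syn across the alkyne with aluminium on the terminal carbon, and hydroxymethylation of the derived alanate with retention should give the 13E allylic alcohol with C15 cis to the C13 methyl.

Step 11
Reactants: 20 allylic alcohol
Product: 21 2,3-O-isopropylidene-ent-2α,3α-dihydroxylabda-7,13E-dien-15-yl acetate
Conditions: Ac2O, pyridine, 4-(dimethylamino)pyridine (cat.), CH2Cl2, 0 to 23 °C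
Reagents that add atoms: acetic anhydride CC(=O)OC(C)=O
Why: Nucleophile-catalysed acylation of the only free hydroxyl, the primary allylic one, gives the acetate while the diol stays masked.

Step 12
Reactants: 21 acetonide acetate
Product: 22 ent-2α,3α-dihydroxylabda-7,13E-dien-15-yl acetate (CNP0280580.2)
Conditions: AcOH/H2O/THF, 45 °C
Reagents that add atoms: none
Why: Acid-catalysed hydrolysis of the isopropylidene acetal frees the diol, while the primary allylic acetate should survive aqueous acetic acid, in which any exchange at the ester returns the same acetate.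

**Compound list**

1 | ethyl (Z)-3-iodoprop-2-enoate | CCOC(=O)/C=C\I | starting material
2 | (Z)-3-iodoprop-2-en-1-ol | OC/C=C\I | intermediate
3 | (Z)-3-bromo-1-iodoprop-1-ene | BrC/C=C\I | intermediate
4 | (S)-(+)-carvone, (5S)-2-methyl-5-(prop-1-en-2-yl)cyclohex-2-en-1-one | O=C1C(C)=CC[C@H](C(C)=C)C1 | starting material
5 | lithium cross-conjugated dienolate of 4 | [Li]OC1=C[C@@H](C(C)=C)CC=C1C | intermediate
6 | (5S)-2,6-dimethyl-5-(prop-1-en-2-yl)cyclohex-2-en-1-one (6-methylcarvone, epimers at C6) | O=C1C(C)=CC[C@H](C(C)=C)C1C | intermediate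
7 | lithium enolate of 6 | [Li]OC1=C(C)[C@@H](C(C)=C)CC=C1C | intermediate
8 | (5R,6R)-6-[(2Z)-3-iodoprop-2-en-1-yl]-2,6-dimethyl-5-(prop-1-en-2-yl)cyclohex-2-en-1-one (iodoallyl trans to isopropenyl) | O=C1C(C)=CC[C@H](C(C)=C)[C@@]1(C)C/C=C\I | intermediate
9 | (4aR,8aR)-2,5,5,8a-tetramethyl-4a,5,8,8a-tetrahydronaphthalen-1(4H)-one (trans ring fusion) | O=C1C(C)=CC[C@@H]2C(C)(C)C=CC[C@@]12C | intermediate
10 | (4aR,8aR)-6,7-cis-dihydroxy-2,5,5,8a-tetramethyl-4a,5,6,7,8,8a-hexahydronaphthalen-1(4H)-one (both OH on the H-4a face) | O=C1C(C)=CC[C@@H]2C(C)(C)[C@@H](O)[C@@H](O)C[C@@]12C | intermediate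
11 | 2,3-O-isopropylidene derivative of 10 | O=C1C(C)=CC[C@@H]2C(C)(C)[C@@H](O3)[C@@H](OC3(C)C)C[C@@]12C | intermediate
12 | (4-bromobut-1-yn-1-yl)trimethylsilane | C[Si](C)(C)C#CCCBr | starting material
13 | [4-(trimethylsilyl)but-3-yn-1-yl]magnesium bromide | C[Si](C)(C)C#CCC[Mg]Br | intermediate
14 | bromomagnesium alkoxide of the C9 tertiary allylic alcohol (oxygen on the CH3-10 face) | Br[Mg]O[C@]1(CCC#C[Si](C)(C)C)C(C)=CC[C@@H]2C(C)(C)[C@@H](O3)[C@@H](OC3(C)C)C[C@@]12C | intermediate
15 | methyl carbonate of the C9 tertiary allylic alcohol (oxygen on the CH3-10 face, 2,3-acetonide) | COC(=O)O[C@]1(CCC#C[Si](C)(C)C)C(C)=CC[C@@H]2C(C)(C)[C@@H](O3)[C@@H](OC3(C)C)C[C@@]12C | intermediate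
16 | 2,3-O-isopropylidene-14-(trimethylsilyl)-15,16-dinor-ent-labd-7-en-13-yne-2α,3α-diol | C[Si](C)(C)C#CCC[C@@H]1C(C)=CC[C@@H]2C(C)(C)[C@@H](O3)[C@@H](OC3(C)C)C[C@@]12C | intermediate
17 | 2,3-O-isopropylidene-15,16-dinor-ent-labd-7-en-13-yne-2α,3α-diol | C#CCC[C@@H]1C(C)=CC[C@@H]2C(C)(C)[C@@H](O3)[C@@H](OC3(C)C)C[C@@]12C | intermediate
18 | (13E)-alkenyl(dimethyl)alane, aluminium on C14 cis to the C13 methyl | C[Al](C)/C=C(\C)CC[C@@H]1C(C)=CC[C@@H]2C(C)(C)[C@@H](O3)[C@@H](OC3(C)C)C[C@@]12C | intermediate
19 | lithium butyl(dimethyl)alkenylalanate derived from 18 | [Li+].CCCC[Al-](C)(C)/C=C(\C)CC[C@@H]1C(C)=CC[C@@H]2C(C)(C)[C@@H](O3)[C@@H](OC3(C)C)C[C@@]12C | intermediate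
20 | 2,3-O-isopropylidene-ent-labda-7,13E-diene-2α,3α,15-triol | OC/C=C(\C)CC[C@@H]1C(C)=CC[C@@H]2C(C)(C)[C@@H](O3)[C@@H](OC3(C)C)C[C@@]12C | intermediate
21 | 2,3-O-isopropylidene-ent-2α,3α-dihydroxylabda-7,13E-dien-15-yl acetate | CC(=O)OC/C=C(\C)CC[C@@H]1C(C)=CC[C@@H]2C(C)(C)[C@@H](O3)[C@@H](OC3(C)C)C[C@@]12C | intermediate
22 | ent-2α,3α-dihydroxylabda-7,13E-dien-15-yl acetate (CNP0280580.2; hydroxyls, H-5 and H-9 on one face, CH3-10 and the side chain on the other) | CC(=O)OC/C=C(\C)CC[C@@H]1C(C)=CC[C@@H]2C(C)(C)[C@@H](O)[C@@H](O)C[C@@]12C | target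

**Step count and risks**

Total step count: 12. Longest linear sequence: 11 steps (steps 1, 2 and 4 to 12, from 1); from carvone the sequence is 10 steps.

Steps most likely to fail:

Step 4. What may go wrong: hydride capture of the vinylpalladium before ring closure, 3-exo closure and ring enlargement of the neopentyl alkylpalladium, migration of the new ring alkene by palladium hydride, or inhibition of the catalyst by amine and lithium salts in the one-flask mode. The fallback replaces the organopalladium closure by a cationic one; it sets out from 6 and returns at 9. Commercial 3-(trimethylsilyl)prop-2-yn-1-ol would be semi-hydrogenated (H2, Pd/CaCO3 poisoned with Pb(OAc)2, quinoline, hexane) to (Z)-3-(trimethylsilyl)prop-2-en-1-ol F1 and brominated (CBr4, PPh3, CH2Cl2) to (Z)-(3-bromoprop-1-en-1-yl)trimethylsilane F2. Enolate 7, made from 6 as in step 4, would be alkylated with F2 to the isolated (5R,6R)-2,6-dimethyl-5-(prop-1-en-2-yl)-6-[(2Z)-3-(trimethylsilyl)prop-2-en-1-yl]cyclohex-2-en-1-one F3. CF3CO2H in CH2Cl2 at 0 °C should then protonate the isopropenyl group to the tertiary C4 cation, which is attacked at the silicon-bearing carbon (vinylsilane-terminated cation–olefin cyclisation, beta-silyl cation at C2) and loses silicon to give 9 with the C2=C3 alkene in place.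

Step 8. What may go wrong: slow ionisation of the hindered tertiary carbonate, hydride delivery to C7 instead of C9, or beta-hydride loss from the allylpalladium to dienes. The fallback delivers the C9 hydrogen by a sigmatropic shift instead of from palladium; it sets out from 14 and returns at 16. Alkoxide 14 would be quenched with aqueous NH4Cl to the tertiary allylic alcohol F4. Oxidative 1,3-transposition with [C5H5NH][CrO3Cl] in CH2Cl2 should give the C7 enone F5, and 1,2-reduction with NaBH4 and CeCl3·7H2O in MeOH (Luche reduction, axial hydride attack) the C7 allylic alcohol F6 with its hydroxyl on the CH3-10 face. Mitsunobu displacement of F6 with 2-nitrobenzenesulfonylhydrazide (PPh3, diethyl azodicarboxylate, N-methylmorpholine, THF, −30 to 23 °C) proceeds with inversion; loss of sulfinic acid gives an allylic diazene that expels N2 by retro-ene transfer of hydrogen to C9 on the H-5 face, which moves the alkene to C7=C8 and gives 16.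

Step 10. What may go wrong: opening of the acetonide by the Lewis-acidic Me3Al, or incomplete transfer of the alkenyl group from aluminium to formaldehyde. The fallback builds the trisubstituted alkene by carbonyl olefination instead of carbometalation; it sets out from 17 and returns at 20. Gold-catalysed Markovnikov hydration of 17 (Ph3PAuNTf2, dioxane/H2O, 60 °C) would give the methyl ketone F7. Horner–Wadsworth–Emmons reaction with triethyl phosphonoacetate and NaH in THF should give mainly the E enoate F8, the Z isomer being removed by chromatography. Reduction of F8 with i-Bu2AlH (CH2Cl2, −78 °C) gives 20.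

Further compounds
F1 | step 4 | (Z)-3-(trimethylsilyl)prop-2-en-1-ol | C[Si](C)(C)/C=C\CO
F2 | step 4 | (Z)-(3-bromoprop-1-en-1-yl)trimethylsilane | C[Si](C)(C)/C=C\CBr
F3 | step 4 | (5R,6R)-2,6-dimethyl-5-(prop-1-en-2-yl)-6-[(2Z)-3-(trimethylsilyl)prop-2-en-1-yl]cyclohex-2-en-1-one | O=C1C(C)=CC[C@H](C(C)=C)[C@@]1(C)C/C=C\[Si](C)(C)C
F4 | step 8 | C9 tertiary allylic alcohol (hydroxyl on the CH3-10 face, 2,3-acetonide) | O[C@]1(CCC#C[Si](C)(C)C)C(C)=CC[C@@H]2C(C)(C)[C@@H](O3)[C@@H](OC3(C)C)C[C@@]12C
F5 | step 8 | transposed C7 enone with the C8=C9 alkene (2,3-acetonide) | C[Si](C)(C)C#CCCC1=C(C)C(=O)C[C@@H]2C(C)(C)[C@@H](O3)[C@@H](OC3(C)C)C[C@@]12C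
F6 | step 8 | C7 allylic alcohol with the C8=C9 alkene (hydroxyl on the CH3-10 face, 2,3-acetonide) | C[Si](C)(C)C#CCCC1=C(C)[C@H](O)C[C@@H]2C(C)(C)[C@@H](O3)[C@@H](OC3(C)C)C[C@@]12C
F7 | step 10 | 2,3-O-isopropylidene-2α,3α-dihydroxy-14,15-dinor-ent-labd-7-en-13-one (methyl ketone) | CC(=O)CC[C@@H]1C(C)=CC[C@@H]2C(C)(C)[C@@H](O3)[C@@H](OC3(C)C)C[C@@]12C
F8 | step 10 | ethyl 2,3-O-isopropylidene-ent-2α,3α-dihydroxylabda-7,13E-dien-15-oate | CCOC(=O)/C=C(\C)CC[C@@H]1C(C)=CC[C@@H]2C(C)(C)[C@@H](O3)[C@@H](OC3(C)C)C[C@@]12C
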